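The synthesis rests on cutting both pyranone rings at their aryl ketone bonds, C4–C4a in ring C and C4''–C4a'' in ring E. One treatment with a dehydrating acid turns two carboxylic acids into acylating carbons and closes both rings, giving the complete biflavone skeleton. The step exploits that C4a (ring A) and C4a'' (ring D) lie ortho to the aryloxy oxygen and ortho/para to two methoxy groups of phloroglucinol-type rings. Ring A offers two identical sites, ring D a single one because C8'' already bears C3' of ring B. The precursor is the finished B–D biaryl carrying two (Z)-3-aryloxycinnamic acid arms, with isopropyl ethers on O4' and O4'''.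

Key step: step 11

Assumption: the C3'–C8'' biaryl axis has no stereodescriptor in the target and is treated as stereochemically undefined, and each enol ether is drawn as the Z isomer expected from anti addition, any E isomer being carried along because the acid of step 11 interconverts the two.

Step 1
Reactants: 1 2-bromo-4-iodophenol
Product: 2 2-bromo-4-iodo-1-isopropoxybenzene
Conditions: iPrBr, K2CO3, DMF, 60 °C
Reagents that add atoms: 2-bromopropane, CC(C)Br
Why: Williamson ether synthesis (SN2 of the potassium phenoxide on 2-bromopropane) that leaves both aryl halides untouched and installs an ether stable to base and palladium yet removable with BCl3 at the end.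

Step 2
Reactants: 2 2-bromo-4-iodo-1-isopropoxybenzene; 3 ethyl propiolate
Product: 4 ethyl 3-(3-bromo-4-isopropoxyphenyl)prop-2-ynoate
Conditions: PdCl2(PPh3)2 (cat.), CuI (cat.), K2CO3, excess 3, THF, 65 °C
Reagents that add atoms: none
Why: Sonogashira coupling with an inorganic base in place of an amine, which would add to the propiolate; zerovalent palladium inserts into C–I much faster than into C–Br, so the bromide is kept for step 4.

Step 3
Reactants: 4 ethyl 3-(3-bromo-4-isopropoxyphenyl)prop-2-ynoate; 5 3,5-dimethoxyphenol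
Product: 6 ethyl (Z)-3-(3-bromo-4-isopropoxyphenyl)-3-(3,5-dimethoxyphenoxy)acrylate
Conditions: K2CO3, DMF, 80 °C
Reagents that add atoms: none
Why: Base-mediated oxa-Michael addition of a phenoxide through oxygen to an arylpropiolate, with anti protonation favouring the Z enol ether; placing it before the biaryl coupling means that no intermediate ever holds a free phenol and an alkynoate together, which would oligomerise.

Step 4
Reactants: 6 ethyl (Z)-3-(3-bromo-4-isopropoxyphenyl)-3-(3,5-dimethoxyphenoxy)acrylate
Product: 7 ethyl (Z)-3-(3,5-dimethoxyphenoxy)-3-[4-isopropoxy-3-(4,4,5,5-tetramethyl-1,3,2-dioxaborolan-2-yl)phenyl]acrylate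
Conditions: B2pin2, PdCl2(dppf) (cat.), KOAc, 1,4-dioxane, 90 °C
Reagents that add atoms: bis(pinacolato)diboron, CC1(C)OB(OC1(C)C)B1OC(C)(C)C(C)(C)O1
Why: Miyaura borylation of an aryl bromide with a base too weak to harm ester or enol ether; putting boron on ring B, with one ortho alkoxy group, avoids the rapid protodeboronation expected for a 2,6-dioxygenated ring D boronate.

Step 5
Reactants: 5 3,5-dimethoxyphenol
Product: 8 2-iodo-3,5-dimethoxyphenol
Conditions: NIS (1.0 equiv), MeCN, 0 °C, dark
Reagents that add atoms: N-iodosuccinimide, O=C1CCC(=O)N1I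
Why: Electrophilic aromatic iodination in which C2 and C4 are both activated by all three oxygens, but C2 is less crowded and statistically doubled, so the 2-iodide should be the main product and the 4-iodide can be removed by chromatography.

Step 6
Reactants: 7 ring B pinacol boronate; 8 2-iodo-3,5-dimethoxyphenol
Product: 9 ethyl (Z)-3-(3,5-dimethoxyphenoxy)-3-[3-(2-hydroxy-4,6-dimethoxyphenyl)-4-isopropoxyphenyl]acrylate
Conditions: Pd(OAc)2 (cat.), SPhos, K3PO4, toluene/H2O, 85 °C
Reagents that add atoms: none
Why: Suzuki–Miyaura coupling with a bulky electron-rich biarylphosphine suited to tri-ortho-substituted biaryls and tolerant of a free phenol, forming the future C3'–C8'' bond at the carbon of ring D that lies between OH and OMe.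

Step 7
Reactants: 10 4-iodophenol
Product: 11 1-iodo-4-isopropoxybenzene
Conditions: iPrBr, K2CO3, DMF, 60 °C
Reagents that add atoms: 2-bromopropane, CC(C)Br
Why: Williamson ether synthesis, as in step 1.

Step 8
Reactants: 11 1-iodo-4-isopropoxybenzene; 3 ethyl propiolate
Product: 12 ethyl 3-(4-isopropoxyphenyl)prop-2-ynoate
Conditions: PdCl2(PPh3)2 (cat.), CuI (cat.), K2CO3, excess 3, THF, 65 °C
Reagents that add atoms: none
Why: The same amine-free Sonogashira coupling as in step 2, the excess of 3 making up for its base-induced self-condensation.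

Step 9
Reactants: 9 biaryl phenol; 12 ethyl 3-(4-isopropoxyphenyl)prop-2-ynoate
Product: 13 (Z,Z)-diethyl diester, ethyl (Z)-3-(3,5-dimethoxyphenoxy)-3-[3-(2-{[(Z)-3-ethoxy-1-(4-isopropoxyphenyl)-3-oxoprop-1-en-1-yl]oxy}-4,6-dimethoxyphenyl)-4-isopropoxyphenyl]acrylate
Conditions: Cs2CO3, 12 (1.5–2 equiv), DMF, 85 °C
Reagents that add atoms: none
Why: Second oxa-Michael addition, in which the caesium phenoxide of 9 attacks the alkynoate, a far better acceptor than the donor-substituted enol ether ester already present, and the excess of 12 keeps aryloxy exchange at that older site in check.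

Step 10
Reactants: 13 (Z,Z)-diethyl diester
Product: 14 (Z,Z)-diacid, (Z)-3-[3-(2-{[(Z)-2-carboxy-1-(4-isopropoxyphenyl)ethenyl]oxy}-4,6-dimethoxyphenyl)-4-isopropoxyphenyl]-3-(3,5-dimethoxyphenoxy)acrylic acid
Conditions: LiOH·H2O, THF/EtOH/H2O, 45 °C; then 1 M HCl, 0 °C, pH 3
Reagents that add atoms: lithium hydroxide, [Li+].[OH-]
Why: Ester saponification by acyl–oxygen cleavage; the β-aryloxy enoates behave as vinylogous carbonates that resist hydroxide at the β-carbon, and brief cold acidification spares the enol ethers.

Step 11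
Reactants: 14 (Z,Z)-diacid
Product: 16 4',4'''-di-O-isopropyl-5,5''-di-O-methyl derivative of the target, via ring-C-closed monoacid 15 (not isolated)
Conditions: P2O5/CH3SO3H (1:10 w/w, Eaton's reagent), ca. 0.02 M, 0 °C → rt; poured onto ice
Reagents that add atoms: none
Why: In P2O5/CH3SO3H each carboxyl group is dehydrated to an acyl methanesulfonate or free acylium ion, this electrophile is captured by the ring carbon next to the ether oxygen of the aryloxy group standing cis to it on the alkene, and proton loss restores aromaticity, which is the intramolecular Friedel–Crafts acylation known to turn 3-aryloxycinnamic acids into flavones, used here at two sites of one molecule. Ring C closes through a six-membered transition state by forming C4–C4a at either of the two equivalent ortho carbons of ring A, probably first (15), and ring E closes in the same six-membered mode by forming C4''–C4a'' at the only free ortho carbon of ring D. Any E enol ether is drawn in because reversible protonation at C3 or C3'' gives an oxocarbenium ion, stabilised by the aryloxy oxygen and the para-isopropoxyaryl ring, in which rotation about the former double bond is free. The chemoselectivity needed is acylation of rings A and D rather than five-membered indenone closure onto rings B and F, and it is secured because the attacked carbons of A and D are ortho or para to three oxygen donors whereas the reachable carbons of B and F are meta to their single alkoxy group. The 3'–8'' linkage is fixed by the substrate, since C8'' is already arylated, and keeping O5'' methylated at low temperature rules out a Wessely–Moser type ring opening that could move the link to C6''. No stereocentre is formed, and dilution with a start at 0 °C favours ring closure over intermolecular acylation and spares the isopropyl ethers.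

Step 12
Reactants: 16 4',4'''-di-O-isopropyl-5,5''-di-O-methyl derivative of the target
Product: 17 target
Conditions: BCl3 (10 equiv), CH2Cl2, −78 °C → rt; then aq. HCl/MeOH
Reagents that add atoms: none
Why: Lewis-acid ether cleavage in which BCl3 removes the secondary isopropyl groups in an SN1-like manner and demethylates only O5 and O5'', where boron sits in a six-membered chelate with the C4 or C4'' carbonyl, while the unchelated 7- and 7''-methyl ethers are inert to BCl3 at or below room temperature.

Compound list
1 | 2-bromo-4-iodophenol | Oc1ccc(I)cc1Br | starting material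
2 | 2-bromo-4-iodo-1-isopropoxybenzene | CC(C)Oc1ccc(I)cc1Br | intermediate
3 | ethyl propiolate | C#CC(=O)OCC | starting material
4 | ethyl 3-(3-bromo-4-isopropoxyphenyl)prop-2-ynoate | CCOC(=O)C#Cc1ccc(OC(C)C)c(Br)c1 | intermediate
5 | 3,5-dimethoxyphenol | COc1cc(O)cc(OC)c1 | starting material
6 | ethyl (Z)-3-(3-bromo-4-isopropoxyphenyl)-3-(3,5-dimethoxyphenoxy)acrylate | CCOC(=O)/C=C(\Oc1cc(OC)cc(OC)c1)c1ccc(OC(C)C)c(Br)c1 | intermediate
7 | ethyl (Z)-3-(3,5-dimethoxyphenoxy)-3-[4-isopropoxy-3-(4,4,5,5-tetramethyl-1,3,2-dioxaborolan-2-yl)phenyl]acrylate | CCOC(=O)/C=C(\Oc1cc(OC)cc(OC)c1)c1ccc(OC(C)C)c(B2OC(C)(C)C(C)(C)O2)c1 | intermediate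
8 | 2-iodo-3,5-dimethoxyphenol | COc1cc(O)c(I)c(OC)c1 | intermediate
9 | ethyl (Z)-3-(3,5-dimethoxyphenoxy)-3-[3-(2-hydroxy-4,6-dimethoxyphenyl)-4-isopropoxyphenyl]acrylate | CCOC(=O)/C=C(\Oc1cc(OC)cc(OC)c1)c1ccc(OC(C)C)c(-c2c(O)cc(OC)cc2OC)c1 | intermediate
10 | 4-iodophenol | Oc1ccc(I)cc1 | starting material
11 | 1-iodo-4-isopropoxybenzene | CC(C)Oc1ccc(I)cc1 | intermediate
12 | ethyl 3-(4-isopropoxyphenyl)prop-2-ynoate | CCOC(=O)C#Cc1ccc(OC(C)C)cc1 | intermediate
13 | (Z,Z)-diethyl diester of 14 | CCOC(=O)/C=C(\Oc1cc(OC)cc(OC)c1)c1ccc(OC(C)C)c(-c2c(OC)cc(OC)cc2O/C(=C\C(=O)OCC)c2ccc(OC(C)C)cc2)c1 | intermediate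
14 | (Z,Z)-diacid: ring B carries the 3-(3,5-dimethoxyphenoxy)acrylic acid, the ring D oxygen carries the 3-(4-isopropoxyphenyl)acrylic acid | COc1cc(OC)c(-c2cc(/C(Oc3cc(OC)cc(OC)c3)=C/C(=O)O)ccc2OC(C)C)c(O/C(=C\C(=O)O)c2ccc(OC(C)C)cc2)c1 | intermediate
15 | ring-C-closed monoacid: 4'-isopropoxy-5,7-dimethoxyflavone bearing at C3' the 2-{[(Z)-2-carboxy-1-(4-isopropoxyphenyl)ethenyl]oxy}-4,6-dimethoxyphenyl group | COc1cc(OC)c2c(=O)cc(-c3ccc(OC(C)C)c(-c4c(OC)cc(OC)cc4O/C(=C\C(=O)O)c4ccc(OC(C)C)cc4)c3)oc2c1 | intermediate
16 | 4',4'''-di-O-isopropyl-5,5''-di-O-methyl derivative of the target | COc1cc(OC)c2c(=O)cc(-c3ccc(OC(C)C)c(-c4c(OC)cc(OC)c5c(=O)cc(-c6ccc(OC(C)C)cc6)oc45)c3)oc2c1 | intermediate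
17 | target | COc1cc(O)c2c(=O)cc(-c3ccc(O)c(-c4c(OC)cc(O)c5c(=O)cc(-c6ccc(O)cc6)oc45)c3)oc2c1 | target

Total step count: 12. Longest linear sequence: 9 steps (1, 2, 3, 4, 6, 9, 10, 11, 12).

Steps most likely to fail

Step 11.
- **Risk:** The closure at the crowded ring D may lag behind that at ring A, so half-closed material stays long in strong acid. This invites loss of the isopropyl groups as cations that re-alkylate the electron-rich rings. It also invites acid cleavage of the still open enol ether with decarboxylation, and intermolecular acylation.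
- **Fallback (sets out from 6, returns at 15):** The two closures are separated, so that each is a short, single cyclisation.
  - Ester 6 is saponified with LiOH to (Z)-3-(3-bromo-4-isopropoxyphenyl)-3-(3,5-dimethoxyphenoxy)acrylic acid F1.
  - This acid is closed alone with P2O5/CH3SO3H to 3'-bromo-4'-isopropoxy-5,7-dimethoxyflavone F2.
  - Miyaura borylation (B2pin2, PdCl2(dppf), KOAc) gives 4'-isopropoxy-5,7-dimethoxy-3'-(pinacolboryl)flavone F3.
  - Suzuki–Miyaura coupling with 8 (Pd(OAc)2, SPhos, K3PO4) gives 3'-(2-hydroxy-4,6-dimethoxyphenyl)-4'-isopropoxy-5,7-dimethoxyflavone F4.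
  - Oxa-Michael addition to 12 (Cs2CO3, DMF) gives the ring-C-closed monoester F5.
  - LiOH at room temperature gives 15, now isolated. Its other half is already an acid-inert flavone, and its single closure leads to 16.

Step 9.
- **Risk:** A hindered, ortho-arylated phenoxide may add only sluggishly to an alkynoate deactivated by its para-alkoxy donor. At the higher temperature then needed, aryloxy exchange at the older enol ether could catch up.
- **Fallback (sets out from 11 and 9, returns at 14):** The acceptor is raised to the aldehyde level.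
  - Iodide 11 is coupled with propargyl alcohol (PdCl2(PPh3)2, CuI, Et3N) to 3-(4-isopropoxyphenyl)prop-2-yn-1-ol F6.
  - MnO2 oxidises this alcohol to 3-(4-isopropoxyphenyl)prop-2-ynal F7.
  - This much stronger acceptor should take up the phenoxide of 9 at room temperature (K2CO3, MeCN) to give the (Z)-3-aryloxycinnamaldehyde monoester F8.
  - Pinnick oxidation (NaClO2, NaH2PO4, excess 2-methyl-2-butene) gives the ring-E-arm monoacid monoester F9.
  - LiOH as in step 10 then gives 14.

Step 6.
- **Risk:** Zerovalent palladium may insert only slowly into a very electron-rich iodophenoxide, and transmetalation at a tri-ortho-substituted axis is hindered. Protodeboronation and hydrodeiodination could then take over.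
- **Fallback (sets out from 8, 12 and 6, returns at 13, bypassing 7 and 9):** The polarity is inverted, and the phenol is masked as the very enol ether needed later.
  - Phenol 8 adds to 12 (K2CO3, DMF) to give ethyl (Z)-3-(2-iodo-3,5-dimethoxyphenoxy)-3-(4-isopropoxyphenyl)acrylate F10.
  - Direct insertion of zinc dust in the presence of LiCl (THF, 50 °C) gives the ring D arylzinc iodide F11. Zinc is chosen over magnesium because an arylmagnesium species would attack its own ester.
  - Negishi coupling with bromide 6 (Pd(OAc)2, SPhos, THF, 60 °C) gives 13.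
  - Palladium inserts into ring B only, never next to the ring D enol ether, so a 5-endo Heck closure to a benzofuran cannot start.

Further compounds
F1 | step 11 | (Z)-3-(3-bromo-4-isopropoxyphenyl)-3-(3,5-dimethoxyphenoxy)acrylic acid | OC(=O)/C=C(\Oc1cc(OC)cc(OC)c1)c1ccc(OC(C)C)c(Br)c1
F2 | step 11 | 3'-bromo-4'-isopropoxy-5,7-dimethoxyflavone | COc1cc(OC)c2c(=O)cc(-c3ccc(OC(C)C)c(Br)c3)oc2c1
F3 | step 11 | 4'-isopropoxy-5,7-dimethoxy-3'-(pinacolboryl)flavone | COc1cc(OC)c2c(=O)cc(-c3ccc(OC(C)C)c(B4OC(C)(C)C(C)(C)O4)c3)oc2c1
F4 | step 11 | 3'-(2-hydroxy-4,6-dimethoxyphenyl)-4'-isopropoxy-5,7-dimethoxyflavone | COc1cc(OC)c2c(=O)cc(-c3ccc(OC(C)C)c(-c4c(O)cc(OC)cc4OC)c3)oc2c1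
F5 | step 11 | ring-C-closed monoester (ethyl ester of 15) | COc1cc(OC)c2c(=O)cc(-c3ccc(OC(C)C)c(-c4c(OC)cc(OC)cc4O/C(=C\C(=O)OCC)c4ccc(OC(C)C)cc4)c3)oc2c1
F6 | step 9 | 3-(4-isopropoxyphenyl)prop-2-yn-1-ol | OCC#Cc1ccc(OC(C)C)cc1
F7 | step 9 | 3-(4-isopropoxyphenyl)prop-2-ynal | O=CC#Cc1ccc(OC(C)C)cc1
F8 | step 9 | (Z)-3-aryloxycinnamaldehyde monoester | CCOC(=O)/C=C(\Oc1cc(OC)cc(OC)c1)c1ccc(OC(C)C)c(-c2c(OC)cc(OC)cc2O/C(=C\C=O)c2ccc(OC(C)C)cc2)c1
F9 | step 9 | ring-E-arm monoacid monoester | CCOC(=O)/C=C(\Oc1cc(OC)cc(OC)c1)c1ccc(OC(C)C)c(-c2c(OC)cc(OC)cc2O/C(=C\C(=O)O)c2ccc(OC(C)C)cc2)c1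
F10 | step 6 | ethyl (Z)-3-(2-iodo-3,5-dimethoxyphenoxy)-3-(4-isopropoxyphenyl)acrylate | CCOC(=O)/C=C(\Oc1cc(OC)cc(OC)c1I)c1ccc(OC(C)C)cc1
F11 | step 6 | ring D arylzinc iodide | CCOC(=O)/C=C(\Oc1cc(OC)cc(OC)c1[Zn]I)c1ccc(OC(C)C)cc1
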